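The plan rests on disconnecting the O1–C2 ether bond of the dihydrofuran ring. C2 is benzylic and para to the free phenol of the syringyl ring (ring C), so a C2 carbinol ionises to a para-quinone methide, which the ring A phenol oxygen traps. In one acid-mediated operation both methoxymethyl ethers fall, the quinone methide forms and the ring closes, C3 steering the aryl group trans. The precursor is an open-chain 2-aryl-1-arylpropane-1,3-diol whose C3 stereocentre comes from an Evans syn aldol reaction between an (S)-oxazolidinone arylacetyl imide (ring A, carrying an allyl group as the latent hydroxypropyl chain) and protected syringaldehyde.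

Key step: step 9

Assumption: 5-allyl-2-hydroxy-3-methoxybenzaldehyde (ortho-formylated eugenol) is taken as a purchasable starting material; the target is numbered as a 2,3-dihydro-1-benzofuran (O1, aryl-bearing C2, hydroxymethyl-bearing C3), ring A being its benzo ring and ring C the syringyl ring.

Step 1
Reactants: 1 5-allyl-2-hydroxy-3-methoxybenzaldehyde
Product: 2 5-allyl-3-methoxy-2-(methoxymethoxy)benzaldehyde
Conditions: MOMCl, i-Pr2NEt, CH2Cl2, 0 °C to rt
Reagents that add atoms: chloromethyl methyl ether, COCCl
Why: O-alkylation of the phenol with the reactive alpha-chloro ether (methoxymethyl ether formation) should give an acetal that survives the basic, enolate and hydride steps and falls off under the acid of the last step.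

Step 2
Reactants: 2 5-allyl-3-methoxy-2-(methoxymethoxy)benzaldehyde
Product: 3 2-[5-allyl-3-methoxy-2-(methoxymethoxy)phenyl]acetonitrile
Conditions: TosMIC, t-BuOK, DME, −30 °C; then MeOH, reflux
Reagents that add atoms: p-toluenesulfonylmethyl isocyanide (TosMIC), Cc1ccc(cc1)S(=O)(=O)C[N+]#[C-]
Why: Van Leusen reductive cyanation, in which the TosMIC anion adds to the aldehyde, the oxazoline intermediate is opened and deformylated by methoxide and loss of sulfinate leaves the one-carbon homologated nitrile, should leave the allyl group and the acetal untouched.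

Step 3
Reactants: 3 2-[5-allyl-3-methoxy-2-(methoxymethoxy)phenyl]acetonitrile
Product: 4 2-[5-allyl-3-methoxy-2-(methoxymethoxy)phenyl]acetic acid
Conditions: NaOH, EtOH/H2O, 80 °C; then cold 1 M HCl to pH 4
Reagents that add atoms: sodium hydroxide, [Na+].[OH-]; water, O
Why: Basic nitrile hydrolysis of the unhindered arylacetonitrile (through the primary amide) should give the acid, the basic medium and a brief cold acidification keeping the methoxymethyl ether in place.

Step 4
Reactants: 4 2-[5-allyl-3-methoxy-2-(methoxymethoxy)phenyl]acetic acid; 5 (S)-4-benzyl-1,3-oxazolidin-2-one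
Product: 7 (S)-4-benzyl-3-{2-[5-allyl-3-methoxy-2-(methoxymethoxy)phenyl]acetyl}-1,3-oxazolidin-2-one, via mixed pivalic anhydride 6 (not isolated)
Conditions: PivCl, Et3N, THF, −20 °C; then 5, LiCl, rt
Reagents that add atoms: none
Why: N-acylation of the Evans auxiliary through the mixed pivalic anhydride, with LiCl and Et3N activating the oxazolidinone, is a standard mild imide synthesis that avoids ketene formation from the arylacetyl unit.

Step 5
Reactants: 8 syringaldehyde (4-hydroxy-3,5-dimethoxybenzaldehyde)
Product: 9 3,5-dimethoxy-4-(methoxymethoxy)benzaldehyde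
Conditions: MOMCl, i-Pr2NEt, CH2Cl2, 0 °C to rt
Reagents that add atoms: chloromethyl methyl ether, COCCl
Why: The same methoxymethyl ether formation on the acidic syringyl phenol masks it during the boron aldol reaction and lets both phenols be released together at the end.

Step 6
Reactants: 7 (S)-4-benzyl-3-{2-[5-allyl-3-methoxy-2-(methoxymethoxy)phenyl]acetyl}-1,3-oxazolidin-2-one; 9 3,5-dimethoxy-4-(methoxymethoxy)benzaldehyde
Product: 11 (S)-4-benzyl-3-{(2S,3S)-2-[5-allyl-3-methoxy-2-(methoxymethoxy)phenyl]-3-[3,5-dimethoxy-4-(methoxymethoxy)phenyl]-3-hydroxypropanoyl}-1,3-oxazolidin-2-one, via Z dibutylboron enolate 10 (not isolated)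
Conditions: Bu2BOTf, i-Pr2NEt, CH2Cl2, −78 to 0 °C; then 9, −78 to 0 °C; pH 7 buffer, MeOH, H2O2
Reagents that add atoms: none
Why: In this Evans syn aldol reaction soft enolisation gives the Z boron enolate, which should add to the aldehyde through a closed chair (Zimmerman–Traxler) transition state on the face away from the benzyl group of the (S)-auxiliary, setting the aryl-bearing carbon (S) (the later C3, which becomes R once the acyl carbon is reduced) and the carbinol carbon (S).

Step 7
Reactants: 11 (S)-4-benzyl-3-{(2S,3S)-2-[5-allyl-3-methoxy-2-(methoxymethoxy)phenyl]-3-[3,5-dimethoxy-4-(methoxymethoxy)phenyl]-3-hydroxypropanoyl}-1,3-oxazolidin-2-one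
Product: 12 (1S,2R)-2-[5-allyl-3-methoxy-2-(methoxymethoxy)phenyl]-1-[3,5-dimethoxy-4-(methoxymethoxy)phenyl]propane-1,3-diol
Conditions: LiBH4, MeOH (1 equiv), THF, 0 °C
Reagents that add atoms: none
Why: Reductive cleavage of the N-acyl oxazolidinone by LiBH4 attacks the exocyclic imide carbonyl, releases the auxiliary for recovery and should give the 1,3-diol with both stereocentres intact when kept cold to suppress retro-aldol cleavage.

Step 8
Reactants: 12 (1S,2R)-2-[5-allyl-3-methoxy-2-(methoxymethoxy)phenyl]-1-[3,5-dimethoxy-4-(methoxymethoxy)phenyl]propane-1,3-diol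
Product: 14 (1S,2R)-1-[3,5-dimethoxy-4-(methoxymethoxy)phenyl]-2-[5-(3-hydroxypropyl)-3-methoxy-2-(methoxymethoxy)phenyl]propane-1,3-diol, via B-alkyl-9-BBN adduct 13 (not isolated)
Conditions: 9-BBN (excess), THF, 0 °C to rt; then NaOH, H2O2, 0 °C
Reagents that add atoms: hydrogen peroxide, OO
Why: Anti-Markovnikov Brown hydroboration–oxidation with the bulky 9-BBN should place boron on the terminal carbon of the allyl group and alkaline peroxide then converts the C–B bond into the primary alcohol, the excess reagent allowing for the borinates formed on the free hydroxyl groups.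

Step 9
Reactants: 14 (1S,2R)-1-[3,5-dimethoxy-4-(methoxymethoxy)phenyl]-2-[5-(3-hydroxypropyl)-3-methoxy-2-(methoxymethoxy)phenyl]propane-1,3-diol
Product: 17 (2S,3R)-2-(4-hydroxy-3,5-dimethoxyphenyl)-3-(hydroxymethyl)-5-(3-hydroxypropyl)-7-methoxy-2,3-dihydro-1-benzofuran, via bisphenol tetraol 15 (not isolated), via para-quinone methide 16 (not isolated)
Conditions: HCl (2 M aq), MeOH, 0 °C to 40 °C, short reaction time
Reagents that add atoms: none
Why: Aqueous HCl in methanol first cleaves both methoxymethyl acetals to bisphenol 15; protonation of the benzylic C1 hydroxyl, which sits para to the freed phenol of ring C, then expels water to give the para-quinone methide 16 (reacting as its O-protonated form). The ring A phenol oxygen adds to the exocyclic methide carbon in an oxa-1,6-conjugate addition that re-aromatises ring C and forms the O1–C2 bond, closing the dihydrofuran ring in 5-exo-trig mode. The closest known reaction type is the acid-catalysed, biomimetic phenylcoumaran ring closure of open-chain beta-5 lignin model diols through a quinone methide. The new C2 stereocentre is controlled by the existing C3 centre, the aryl group adding anti to the hydroxymethyl group to give the trans (2S,3R) ring, so the carbinol configuration of 14 is immaterial because C1 is planarised. The step needs attack by the ring A phenol in preference to methanol or the primary hydroxyl: the benzylic methyl ether formed by methanol re-ionises, a four-membered ring from the C3 hydroxymethyl is disfavoured, and the phenol is held five atoms from the electrophilic carbon. Mild, brief acid treatment is chosen so that C3 is not put at risk by reversible elimination towards a stilbene.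

Compound list
1 | 5-allyl-2-hydroxy-3-methoxybenzaldehyde | C=CCc1cc(OC)c(O)c(C=O)c1 | starting material
2 | 5-allyl-3-methoxy-2-(methoxymethoxy)benzaldehyde | C=CCc1cc(OC)c(OCOC)c(C=O)c1 | intermediate
3 | 2-[5-allyl-3-methoxy-2-(methoxymethoxy)phenyl]acetonitrile | C=CCc1cc(OC)c(OCOC)c(CC#N)c1 | intermediate
4 | 2-[5-allyl-3-methoxy-2-(methoxymethoxy)phenyl]acetic acid | C=CCc1cc(OC)c(OCOC)c(CC(=O)O)c1 | intermediate
5 | (S)-4-benzyl-1,3-oxazolidin-2-one | O=C1N[C@@H](Cc2ccccc2)CO1 | starting material
6 | 2-[5-allyl-3-methoxy-2-(methoxymethoxy)phenyl]acetic pivalic anhydride (mixed anhydride, not isolated) | C=CCc1cc(OC)c(OCOC)c(CC(=O)OC(=O)C(C)(C)C)c1 | intermediate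
7 | (S)-4-benzyl-3-{2-[5-allyl-3-methoxy-2-(methoxymethoxy)phenyl]acetyl}-1,3-oxazolidin-2-one | C=CCc1cc(OC)c(OCOC)c(CC(=O)N2[C@@H](Cc3ccccc3)COC2=O)c1 | intermediate
8 | syringaldehyde (4-hydroxy-3,5-dimethoxybenzaldehyde) | COc1cc(C=O)cc(OC)c1O | starting material
9 | 3,5-dimethoxy-4-(methoxymethoxy)benzaldehyde | COCOc1c(OC)cc(C=O)cc1OC | intermediate
10 | Z dibutylboron enolate of 7 (boron on the enolate oxygen, aryl group cis to it; not isolated) | CCCCB(CCCC)O/C(=C\c1cc(CC=C)cc(OC)c1OCOC)N1[C@@H](Cc2ccccc2)COC1=O | intermediate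
11 | (S)-4-benzyl-3-{(2S,3S)-2-[5-allyl-3-methoxy-2-(methoxymethoxy)phenyl]-3-[3,5-dimethoxy-4-(methoxymethoxy)phenyl]-3-hydroxypropanoyl}-1,3-oxazolidin-2-one | O=C1OC[C@H](Cc2ccccc2)N1C(=O)[C@@H](c1cc(CC=C)cc(OC)c1OCOC)[C@H](O)c1cc(OC)c(OCOC)c(OC)c1 | intermediate
12 | (1S,2R)-2-[5-allyl-3-methoxy-2-(methoxymethoxy)phenyl]-1-[3,5-dimethoxy-4-(methoxymethoxy)phenyl]propane-1,3-diol | OC[C@@H](c1cc(CC=C)cc(OC)c1OCOC)[C@H](O)c1cc(OC)c(OCOC)c(OC)c1 | intermediate
13 | B-alkyl-9-BBN adduct of 12 (boron on the terminal carbon of the former allyl group, hydroxyl groups drawn free; not isolated) | OC[C@@H](c1cc(CCCB2C3CCCC2CCC3)cc(OC)c1OCOC)[C@H](O)c1cc(OC)c(OCOC)c(OC)c1 | intermediate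
14 | (1S,2R)-1-[3,5-dimethoxy-4-(methoxymethoxy)phenyl]-2-[5-(3-hydroxypropyl)-3-methoxy-2-(methoxymethoxy)phenyl]propane-1,3-diol | OC[C@@H](c1cc(CCCO)cc(OC)c1OCOC)[C@H](O)c1cc(OC)c(OCOC)c(OC)c1 | intermediate
15 | (1S,2R)-1-(4-hydroxy-3,5-dimethoxyphenyl)-2-[2-hydroxy-5-(3-hydroxypropyl)-3-methoxyphenyl]propane-1,3-diol (not isolated) | OC[C@@H](c1cc(CCCO)cc(OC)c1O)[C@H](O)c1cc(OC)c(O)c(OC)c1 | intermediate
16 | 4-{(2R)-3-hydroxy-2-[2-hydroxy-5-(3-hydroxypropyl)-3-methoxyphenyl]propylidene}-2,6-dimethoxycyclohexa-2,5-dien-1-one (para-quinone methide, not isolated) | OC[C@@H](c1cc(CCCO)cc(OC)c1O)C=C1C=C(OC)C(=O)C(OC)=C1 | intermediate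
17 | (2S,3R)-2-(4-hydroxy-3,5-dimethoxyphenyl)-3-(hydroxymethyl)-5-(3-hydroxypropyl)-7-methoxy-2,3-dihydro-1-benzofuran | COc1cc([C@H]2Oc3c(OC)cc(CCCO)cc3[C@@H]2CO)cc(OC)c1O | target

Total step count: 9. Longest linear sequence: 8 steps (steps 1, 2, 3, 4, 6, 7, 8 and 9); step 5 is a one-step branch.

Steps most likely to fail

Step 9. The quinone methide may be diverted before the ring closes, by loss of formaldehyde towards a stilbene or by intermolecular attack leading to oligomers, and prolonged acid may erode the C3 configuration through reversible elimination. The fallback sets out from 14 and generates the quinone methide without acid. TMSBr in CH2Cl2 at −30 to 0 °C cleaves both methoxymethyl ethers and converts the benzylic carbinol into the benzylic bromide F1. Shaking that solution with saturated aqueous NaHCO3 eliminates HBr in a 1,6-sense and gives the neutral para-quinone methide 16, where the route is rejoined and ring closure to 17 follows.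

Step 6. The acidic alpha-aryl centre may give poor facial selectivity, or the adduct may suffer retro-aldol cleavage and epimerisation during the boron enolate reaction and its work-up. The fallback sets out from acid 4 and sets C3 by catalyst-controlled ketone reduction under dynamic kinetic resolution instead of an auxiliary aldol reaction.
- MeI and K2CO3 in DMF give methyl ester F2.
- Its lithium enolate (LiN(i-Pr)2, THF, −78 °C) adds to aldehyde 9 to give the racemic beta-hydroxy ester F3 as a mixture of diastereomers.
- Dess–Martin periodinane oxidises it to the configurationally labile beta-keto ester F4.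
- Noyori asymmetric transfer hydrogenation with RuCl[(S,S)-TsDPEN](p-cymene) in HCO2H/Et3N (catalyst enantiomer chosen to deliver the 2S ester) should give the (2S)-beta-hydroxy ester F5.
- LiBH4 reduces it to diol F6, which has the (2R) centre of 12 and either carbinol configuration.
- The conditions of step 8 convert it into triol F7, and the conditions of step 9 bring the sequence back to the route at quinone methide 16, where the carbinol configuration no longer matters.

Step 7. The basic hydride medium may trigger retro-aldol cleavage or epimerisation at the alpha-aryl carbon, or hydride may open the oxazolidinone ring instead of cleaving the exocyclic acyl group. The fallback sets out from 11. LiOH/H2O2 in THF/H2O at 0 °C hydrolyses the imide to the beta-hydroxy acid F8, with recovery of 5. Excess BH3·THF then reduces the carboxylic acid and hydroborates the allyl group in the same flask, and NaOH/H2O2 work-up gives triol 14, where the route is rejoined.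

Further compounds
F1 | step 9 | 4-{(2R)-1-bromo-3-hydroxy-2-[2-hydroxy-5-(3-hydroxypropyl)-3-methoxyphenyl]propyl}-2,6-dimethoxyphenol (bromide centre as a mixture) | OC[C@@H](c1cc(CCCO)cc(OC)c1O)C(Br)c1cc(OC)c(O)c(OC)c1
F2 | step 6 | methyl 2-[5-allyl-3-methoxy-2-(methoxymethoxy)phenyl]acetate | C=CCc1cc(OC)c(OCOC)c(CC(=O)OC)c1
F3 | step 6 | methyl 2-[5-allyl-3-methoxy-2-(methoxymethoxy)phenyl]-3-[3,5-dimethoxy-4-(methoxymethoxy)phenyl]-3-hydroxypropanoate (racemic, mixture of diastereomers) | COC(=O)C(c1cc(CC=C)cc(OC)c1OCOC)C(O)c1cc(OC)c(OCOC)c(OC)c1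
F4 | step 6 | methyl 2-[5-allyl-3-methoxy-2-(methoxymethoxy)phenyl]-3-[3,5-dimethoxy-4-(methoxymethoxy)phenyl]-3-oxopropanoate (racemic) | COC(=O)C(c1cc(CC=C)cc(OC)c1OCOC)C(=O)c1cc(OC)c(OCOC)c(OC)c1
F5 | step 6 | methyl (2S)-2-[5-allyl-3-methoxy-2-(methoxymethoxy)phenyl]-3-[3,5-dimethoxy-4-(methoxymethoxy)phenyl]-3-hydroxypropanoate (carbinol configuration set by the catalyst) | COC(=O)[C@@H](c1cc(CC=C)cc(OC)c1OCOC)C(O)c1cc(OC)c(OCOC)c(OC)c1
F6 | step 6 | (2R)-2-[5-allyl-3-methoxy-2-(methoxymethoxy)phenyl]-1-[3,5-dimethoxy-4-(methoxymethoxy)phenyl]propane-1,3-diol (either C1 configuration) | OC[C@@H](c1cc(CC=C)cc(OC)c1OCOC)C(O)c1cc(OC)c(OCOC)c(OC)c1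
F7 | step 6 | (2R)-1-[3,5-dimethoxy-4-(methoxymethoxy)phenyl]-2-[5-(3-hydroxypropyl)-3-methoxy-2-(methoxymethoxy)phenyl]propane-1,3-diol (either C1 configuration) | OC[C@@H](c1cc(CCCO)cc(OC)c1OCOC)C(O)c1cc(OC)c(OCOC)c(OC)c1
F8 | step 7 | (2S,3S)-2-[5-allyl-3-methoxy-2-(methoxymethoxy)phenyl]-3-[3,5-dimethoxy-4-(methoxymethoxy)phenyl]-3-hydroxypropanoic acid | OC(=O)[C@@H](c1cc(CC=C)cc(OC)c1OCOC)[C@H](O)c1cc(OC)c(OCOC)c(OC)c1
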